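**Retrosynthetic overview**
1. Galbulin 8 ⇐ tetralone 6: removal of the C4 carbonyl (last step).
2. 6 ⇐ lactone 3 + veratrole 4: one-pot Friedel–Crafts alkylation (C1–aryl), then ring-closing acylation (C4–C4a), which sets C1.
3. 3 ⇐ tiglic aldehyde 1 + veratraldehyde 2: the C1–C2 bond (target numbering) joins the enal β-carbon to the aldehyde carbon, two normally electrophilic carbons, through a carbene-generated homoenolate. This sets the C2 methyl centre.
4. Ring order: temporary lactone ring (step 1), then the carbocyclic ring of the tetralin (step 2); both arenes are bought.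

Assumption: the target SMILES is (1S,2S,3R)-galbulin (all-trans, the (−)-enantiomer); catalyst-bound species, carbocations and minor epimers that converge on a numbered compound in the same flask are described in words and not numbered.

**Step 1**
Reactants: 1 (E)-2-methylbut-2-enal (tiglic aldehyde, 1.5 equiv); 2 3,4-dimethoxybenzaldehyde (veratraldehyde)
Product: 3 (3S,4S)-5-(3,4-dimethoxyphenyl)-3,4-dimethyloxolan-2-one (both C5 epimers, carried on together)
Conditions: (5aR,10bS)-2-(2,4,6-trimethylphenyl)-5a,10b-dihydro-4H,6H-indeno[2,1-b][1,2,4]triazolo[4,3-d][1,4]oxazin-2-ium chloride (15 mol%), DBU (20 mol%), Ti(OiPr)4 (20 mol%), CH2Cl2, 25 → 40 °C; then DBU (1 equiv), 40 °C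
Reagents that add atoms: none
Why: Proposed new method: the N-aryl triazolylidene adds to enal 1 to give a Breslow intermediate whose β-carbon is now nucleophilic (homoenolate) and attacks the Ti(OiPr)4-activated aldehyde carbon of 2, then α-protonation gives an acyl azolium that the new alkoxide closes to the lactone with release of the carbene; the aminoindanol backbone shields one face of the homoenolate and so sets lactone C4 as S (the only centre that must come from the catalyst), DBU equilibrates C3 to the trans (3S) configuration, and C5 is left uncontrolled because step 2 erases it; the closest known reaction type is the carbene-catalysed homoenolate annulation of enals with aryl aldehydes to γ-butyrolactones and its chiral triazolium/Ti(OiPr)4 cooperative variants, here extended to an α,β-dialkyl enal and an electron-rich aldehyde.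

**Step 2**
Reactants: 3 (3S,4S)-5-(3,4-dimethoxyphenyl)-3,4-dimethyloxolan-2-one; 4 1,2-dimethoxybenzene (veratrole, 2 equiv)
Product: 6 (2S,3R,4S)-4-(3,4-dimethoxyphenyl)-6,7-dimethoxy-2,3-dimethyl-3,4-dihydronaphthalen-1(2H)-one, via diaryl acid 5 (not isolated)
Conditions: TfOH (20 mol%), (CF3)2CHOH, 0 °C → rt; evaporate; (CF3CO)2O (3 equiv), CF3CO2H/CH2Cl2, 0 °C → rt; then NaOMe (cat.), MeOH, rt
Reagents that add atoms: none
Why: Tandem Friedel–Crafts alkylation/acylation (the classical lactone + arene → 4-substituted 1-tetralone sequence): acid ionises the benzylic C5–O bond of either C5 epimer of 3 to one 3,4-dimethoxybenzylic cation, which 4 captures at its 4-position to give 5 (that carbon now carries two identical aryl groups and is no stereocentre), and the mixed anhydride then acylates, para to a methoxy group, one of the two diastereotopic rings through a chair-like transition state with the spectator aryl equatorial and anti to the ring bond, which sets tetralone C4 trans to the neighbouring methyl, while the enolisable C2 is held in the all-equatorial trans configuration by the NaOMe equilibration.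

**Step 3**
Reactants: 6 (2S,3R,4S)-4-(3,4-dimethoxyphenyl)-6,7-dimethoxy-2,3-dimethyl-3,4-dihydronaphthalen-1(2H)-one
Product: 8 (1S,2S,3R)-1-(3,4-dimethoxyphenyl)-6,7-dimethoxy-2,3-dimethyl-1,2,3,4-tetrahydronaphthalene (galbulin), via tosylhydrazone 7 (not isolated)
Conditions: TsNHNH2 (1.3 equiv), AcOH (cat.), EtOH, 80 °C; evaporate; catecholborane (3 equiv), CHCl3, 0 °C → rt; then NaOAc·3H2O, reflux
Reagents that add atoms: p-toluenesulfonyl hydrazide, Cc1ccc(cc1)S(=O)(=O)NN (its atoms are carried only in 7 and are lost before 8)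
Why: Caglioti/Kabalka reductive deoxygenation of a tosylhydrazone (a mild Wolff–Kishner variant): hydride adds to C=N, acetate triggers loss of sulfinate and the diazene loses N2 to leave CH2, and because no benzylic cation or alkene is formed at that carbon the adjacent methyl-bearing centre and the other two stereocentres are untouched.

**Compound list**
1 | (E)-2-methylbut-2-enal (tiglic aldehyde) | C/C=C(\C)C=O | starting material
2 | 3,4-dimethoxybenzaldehyde (veratraldehyde) | COc1ccc(C=O)cc1OC | starting material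
3 | (3S,4S)-5-(3,4-dimethoxyphenyl)-3,4-dimethyloxolan-2-one, mixture of C5 epimers (5R, aryl cis to the C4 methyl, expected major; 5S minor) | O=C1[C@@H](C)[C@H](C)C(c2ccc(OC)c(OC)c2)O1 | intermediate
4 | 1,2-dimethoxybenzene (veratrole) | COc1ccccc1OC | starting material
5 | (2S,3R)-4,4-bis(3,4-dimethoxyphenyl)-2,3-dimethylbutanoic acid | OC(=O)[C@@H](C)[C@H](C)C(c1ccc(OC)c(OC)c1)c1ccc(OC)c(OC)c1 | intermediate
6 | (2S,3R,4S)-4-(3,4-dimethoxyphenyl)-6,7-dimethoxy-2,3-dimethyl-3,4-dihydronaphthalen-1(2H)-one | COc1ccc([C@H]2c3cc(OC)c(OC)cc3C(=O)[C@@H](C)[C@@H]2C)cc1OC | intermediate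
7 | N'-[(2S,3R,4S)-4-(3,4-dimethoxyphenyl)-6,7-dimethoxy-2,3-dimethyl-3,4-dihydronaphthalen-1(2H)-ylidene]-4-methylbenzenesulfonohydrazide (tosylhydrazone of 6) | COc1ccc([C@H]2c3cc(OC)c(OC)cc3C(=NNS(=O)(=O)c3ccc(C)cc3)[C@@H](C)[C@@H]2C)cc1OC | intermediate
8 | (1S,2S,3R)-1-(3,4-dimethoxyphenyl)-6,7-dimethoxy-2,3-dimethyl-1,2,3,4-tetrahydronaphthalene (galbulin) | COc1ccc([C@H]2c3cc(OC)c(OC)cc3C[C@@H](C)[C@@H]2C)cc1OC | target

**Totals**
Total step count: 3. Longest linear sequence: 3 steps (1 + 2 → 3 → 6 → 8).

**Steps most likely to fail, with fallbacks**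

Step 1 (highest risk). An α,β-dialkyl enal forms the homoenolate slowly, the electron-rich aldehyde is a weak electrophile, and the level and sense of enantio-induction at lactone C4 are untested. If the sense is opposite, the commercially available mirror-image triazolium salt is used. Partial enantiopurity can be upgraded by recrystallising 6.
Fallback, setting out from 2 and coming back at 3, uses a stoichiometric chiral homoenolate equivalent:
- (E)-But-2-en-1-ol is carbamoylated (NaH, ClC(O)N(iPr)2, THF) to (E)-but-2-en-1-yl N,N-diisopropylcarbamate F1.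
- Deprotonation with n-BuLi/(−)-sparteine in pentane/cyclohexane at −78 °C (crystallisation-driven resolution of the lithium complex), transmetalation with Ti(OiPr)4 and addition of 2 give the anti homoaldol adduct (1Z,3S,4S)-4-(3,4-dimethoxyphenyl)-4-hydroxy-3-methylbut-1-en-1-yl N,N-diisopropylcarbamate F2. (+)-Sparteine is used instead if the (−)-alkaloid delivers the mirror image.
- MeOH/MeSO3H with Hg(OAc)2 (cat.) converts F2 into the lactol ether (4S,5S)-5-(3,4-dimethoxyphenyl)-2-methoxy-4-methyloxolane F3.
- mCPBA/BF3·OEt2 oxidises it to (4S,5S)-5-(3,4-dimethoxyphenyl)-4-methyloxolan-2-one F4.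
- LiN(iPr)2/MeI (THF, −78 °C) methylates the enolate trans to the C4 methyl and gives the (5S) epimer of 3, which enters step 2 unchanged.

Step 2. Two risks: proton loss and re-protonation of the benzylic cation before veratrole capture would erode the adjacent methyl centre, and the ring-selecting acylation may give some of the tetralone C4 epimer.
Fallback, setting out from 3 and coming back at 8, makes the aryl–C1 ring bond by a fast intramolecular cation cyclisation instead:
- Hydrogenolysis of the benzylic C–O bond of 3 (H2, Pd/C, AcOH) gives (2S,3R)-4-(3,4-dimethoxyphenyl)-2,3-dimethylbutanoic acid F5.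
- MeNHOMe·HCl/EDC gives the Weinreb amide (2S,3R)-4-(3,4-dimethoxyphenyl)-N-methoxy-N,2,3-trimethylbutanamide F6.
- 3,4-(MeO)2C6H3MgBr (THF, 0 °C) gives the ketone (2S,3R)-1,4-bis(3,4-dimethoxyphenyl)-2,3-dimethylbutan-1-one F7.
- NaBH4 (MeOH, 0 °C) gives the alcohol (2S,3R)-1,4-bis(3,4-dimethoxyphenyl)-2,3-dimethylbutan-1-ol F8 (C1 epimers).
- BF3·OEt2 in CH2Cl2 at 0 °C ionises F8 to the benzylic cation, which closes onto the other ring with the aryl pseudo-equatorial and trans to the neighbouring methyl, giving 8 directly.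
Because the trans-dimethyl unit of 3 is locally twofold-symmetric, exchanging the roles of its two ends gives the same enantiomer of 8.

Step 3. The ketone is hindered and deactivated by the para methoxy group, so hydrazone formation or hydride addition may stall.
Fallback, setting out from 6 and coming back at 8: HSCH2CH2SH/BF3·OEt2 (CH2Cl2, rt) converts 6 into its 1,3-dithiolane, (2'S,3'R,4'S)-4'-(3,4-dimethoxyphenyl)-6',7'-dimethoxy-2',3'-dimethyl-3',4'-dihydro-2'H-spiro[1,3-dithiolane-2,1'-naphthalene] F9, and Raney nickel in refluxing EtOH desulfurises it to 8.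

**Further compounds**
F1 | step 1 | (E)-but-2-en-1-yl N,N-diisopropylcarbamate | C/C=C/COC(=O)N(C(C)C)C(C)C
F2 | step 1 | (1Z,3S,4S)-4-(3,4-dimethoxyphenyl)-4-hydroxy-3-methylbut-1-en-1-yl N,N-diisopropylcarbamate | CC(C)N(C(C)C)C(=O)O/C=C\[C@H](C)[C@H](O)c1ccc(OC)c(OC)c1
F3 | step 1 | (4S,5S)-5-(3,4-dimethoxyphenyl)-2-methoxy-4-methyloxolane (anomer mixture) | COC1C[C@H](C)[C@@H](c2ccc(OC)c(OC)c2)O1
F4 | step 1 | (4S,5S)-5-(3,4-dimethoxyphenyl)-4-methyloxolan-2-one | O=C1C[C@H](C)[C@@H](c2ccc(OC)c(OC)c2)O1
F5 | step 2 | (2S,3R)-4-(3,4-dimethoxyphenyl)-2,3-dimethylbutanoic acid | OC(=O)[C@@H](C)[C@H](C)Cc1ccc(OC)c(OC)c1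
F6 | step 2 | (2S,3R)-4-(3,4-dimethoxyphenyl)-N-methoxy-N,2,3-trimethylbutanamide | CON(C)C(=O)[C@@H](C)[C@H](C)Cc1ccc(OC)c(OC)c1
F7 | step 2 | (2S,3R)-1,4-bis(3,4-dimethoxyphenyl)-2,3-dimethylbutan-1-one | COc1ccc(cc1OC)C(=O)[C@@H](C)[C@H](C)Cc1ccc(OC)c(OC)c1
F8 | step 2 | (2S,3R)-1,4-bis(3,4-dimethoxyphenyl)-2,3-dimethylbutan-1-ol (C1 epimers) | COc1ccc(cc1OC)C(O)[C@@H](C)[C@H](C)Cc1ccc(OC)c(OC)c1
F9 | step 3 | (2'S,3'R,4'S)-4'-(3,4-dimethoxyphenyl)-6',7'-dimethoxy-2',3'-dimethyl-3',4'-dihydro-2'H-spiro[1,3-dithiolane-2,1'-naphthalene] | COc1ccc([C@H]2c3cc(OC)c(OC)cc3C3(SCCS3)[C@@H](C)[C@@H]2C)cc1OC
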